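**Plan**

Rings: A is the terminal naphthol joined through C2, B the central naphthol joined through C2 and C4, C the terminal naphthol joined through C4; each is numbered as an 8-methoxynaphthalen-1-ol.
Retrosynthesis first frees the ring C hydroxyl from a benzyl ether and the A and B hydroxyls from an O–Si–O bridge, then cuts the A C2–B C2 biaryl bond.
That bond lies ortho to a hydroxyl on both rings (A C1–OH and B C1–OH), so the two oxygens can be tied through one silicon atom and the coupling made intramolecular.
The two Si–O bonds are cut next, and last the B C4–C C4 bond, which goes back to para–para oxidative dimerisation of two molecules of 8-methoxynaphthalen-1-ol.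
Forward: B–C dimer from two molecules of the monomer, monobenzylation, ortho-bromination of a third monomer (ring A), silylene tethering, palladium-catalysed C–H arylation closing a seven-membered dioxasilepine (the only ring formed), desilylation, hydrogenolysis.
Stereochemistry: the target has no stereocentre and neither biaryl axis is configurationally fixed, so nothing needs to be controlled.

Key step: step 5

Remark on the chemistry: 8-methoxynaphthalen-1-ol is taken as a purchasable material, and the target is made as drawn, without axial descriptors.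

**Route**

Step 1
Reactants: 1 8-methoxynaphthalen-1-ol (two molecules, one becoming ring B and one ring C)
Product: 3 5,5'-dimethoxy-[1,1'-binaphthalene]-4,4'-diol, via binaphthoquinone 2 (not isolated)
Conditions: Ag2O (1.1 equiv per naphthol), CH2Cl2, rt, dark; filter through Celite; then Na2S2O4, THF/H2O, rt, Ar
Reagents that add atoms: 8-methoxynaphthalen-1-ol (the second molecule of 1), COc1cccc2cccc(O)c12
Why: Oxidative phenol coupling of two naphthoxyl radicals derived from 1 should join the unhindered para carbons (C4–C4'), and carrying the oxidation through to the extended quinone before dithionite reduction avoids a mixture caused by the dimer being oxidised more easily than the monomer.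

Step 2
Reactants: 3 5,5'-dimethoxy-[1,1'-binaphthalene]-4,4'-diol; 4 benzyl bromide
Product: 5 4'-(benzyloxy)-5,5'-dimethoxy-[1,1'-binaphthalen]-4-ol
Conditions: BnBr (1.0 equiv), K2CO3 (1.1 equiv), degassed DMF, rt, Ar
Reagents that add atoms: benzyl bromide, BrCc1ccccc1
Why: Williamson ether synthesis on a symmetric bis-naphthol with one equivalent of halide should give the mono-ether as the main component of a statistical mixture, from which diol 3 is recovered and recycled.

Step 3
Reactants: 1 8-methoxynaphthalen-1-ol; 6 N-bromosuccinimide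
Product: 7 2-bromo-8-methoxynaphthalen-1-ol
Conditions: NBS (1.0 equiv), iPr2NH (10 mol %), CH2Cl2, 0 °C
Reagents that add atoms: N-bromosuccinimide, O=C1CCC(=O)N1Br
Why: Amine-catalysed electrophilic ortho-bromination of a phenol delivers bromine next to the free hydroxyl through an N-bromoamine and ammonium naphthoxide pair, while the uncatalysed para pathway is slow in CH2Cl2 at 0 °C.

Step 4
Reactants: 7 2-bromo-8-methoxynaphthalen-1-ol; 8 di-tert-butylsilyl bis(trifluoromethanesulfonate); 5 4'-(benzyloxy)-5,5'-dimethoxy-[1,1'-binaphthalen]-4-ol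
Product: 10 {4-[4-(benzyloxy)-5-methoxynaphthalen-1-yl]-8-methoxynaphthalen-1-yl}oxy[(2-bromo-8-methoxynaphthalen-1-yl)oxy]di-tert-butylsilane, via silyl triflate 9 (not isolated)
Conditions: 7 (1.05 equiv), tBu2Si(OTf)2 (1.0 equiv), Et3N, CH2Cl2, 0 °C, 30 min; then 5 (0.9 equiv), Et3N, DMAP (cat.), DMF, 0 to 60 °C
Reagents that add atoms: di-tert-butylsilyl bis(trifluoromethanesulfonate), CC(C)(C)[Si](OS(=O)(=O)C(F)(F)F)(OS(=O)(=O)C(F)(F)F)C(C)(C)C
Why: Stepwise silyl ether formation should work because the first triflate is displaced quickly at 0 °C while the hindered aryloxysilyl triflate waits for the second naphthol, and the short cold first stage is meant to keep the peri methoxy group from attacking silicon.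

Step 5
Reactants: 10 silylene-bridged bis(naphthyl ether)
Product: 11 di-tert-butylsilylene derivative (seven-membered 1,3,2-dioxasilepine, silicon bridging O1 and O1') of 4-[4-(benzyloxy)-5-methoxynaphthalen-1-yl]-8,8'-dimethoxy-[2,2'-binaphthalene]-1,1'-diol
Conditions: Pd(OAc)2 (10 mol %), PCy3·HBF4 (20 mol %), CsOPiv (2 equiv), 4 Å MS, p-xylene, 140 °C, Ar
Reagents that add atoms: none
Why: Zerovalent palladium formed from Pd(OAc)2 and the phosphine inserts into the A C2–Br bond, bromide is exchanged for pivalate, and carboxylate-assisted concerted metalation–deprotonation at B C2–H gives an eight-membered diaryl palladacycle of divalent palladium, whose reductive elimination forms the A C2–B C2 bond. The closest known reaction type is the silicon-tethered palladium-catalysed intramolecular C–H arylation of phenols that gives unsymmetrical 2,2'-biphenols and binaphthols. The one ring formed, the seven-membered dioxasilepine, closes through this biaryl bond, by ring contraction of the palladacycle on reductive elimination. No stereocentre is created, and the new axis carries only the two bridged oxygens and two hydrogens at its ortho positions, so it needs no control. The selectivity needed is ortho–ortho union in place of the para coupling that free 1-naphthols prefer; the O–Si–O bridge secures it, because B C2–H is the only aryl C–H ortho to the B oxygen (the other ortho carbon is the ring-fusion atom C8a) and so the only one the tethered arylpalladium can reach, while B C4 already carries ring C and ring C is capped as its benzyl ether.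

Step 6
Reactants: 11 dinaphtho-dioxasilepine
Product: 12 4-[4-(benzyloxy)-5-methoxynaphthalen-1-yl]-8,8'-dimethoxy-[2,2'-binaphthalene]-1,1'-diol
Conditions: Bu4NF (2.5 equiv), AcOH (2.5 equiv), degassed THF, 0 °C to rt, Ar
Reagents that add atoms: none
Why: Fluoride-induced desilylation cleaves both aryl Si–O bonds, driven by the strong Si–F bond and the good naphthoxide leaving groups, while acetic acid keeps the electron-rich naphthols protonated and the benzyl ether is inert.

Step 7
Reactants: 12 benzyl-protected ternaphthol
Product: 13 4-(4-hydroxy-5-methoxynaphthalen-1-yl)-8,8'-dimethoxy-[2,2'-binaphthalene]-1,1'-diol (target)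
Conditions: H2 (1 atm), 10% Pd/C, EtOAc/MeOH, rt
Reagents that add atoms: none
Why: Catalytic hydrogenolysis removes the benzyl aryl ether without touching naphthalene rings or aryl methyl ethers at 1 atm and rt, and the reducing medium protects the oxidation-prone product.

**Compound list**

1 | 8-methoxynaphthalen-1-ol | COc1cccc2cccc(O)c12 | starting material
2 | (E)-5,5'-dimethoxy-4H,4'H-[1,1'-binaphthalenylidene]-4,4'-dione (binaphthoquinone, drawn as the less crowded E isomer; the geometry is erased on reduction) | O=C1C=C/C(=C2/C=CC(=O)c3c(OC)cccc23)c2cccc(OC)c12 | intermediate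
3 | 5,5'-dimethoxy-[1,1'-binaphthalene]-4,4'-diol | COc1cccc2c(-c3ccc(O)c4c(OC)cccc34)ccc(O)c12 | intermediate
4 | benzyl bromide | BrCc1ccccc1 | starting material
5 | 4'-(benzyloxy)-5,5'-dimethoxy-[1,1'-binaphthalen]-4-ol | COc1cccc2c(-c3ccc(OCc4ccccc4)c4c(OC)cccc34)ccc(O)c12 | intermediate
6 | N-bromosuccinimide | O=C1CCC(=O)N1Br | starting material
7 | 2-bromo-8-methoxynaphthalen-1-ol | COc1cccc2ccc(Br)c(O)c12 | intermediate
8 | di-tert-butylsilyl bis(trifluoromethanesulfonate) | CC(C)(C)[Si](OS(=O)(=O)C(F)(F)F)(OS(=O)(=O)C(F)(F)F)C(C)(C)C | starting material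
9 | [(2-bromo-8-methoxynaphthalen-1-yl)oxy]di-tert-butylsilyl trifluoromethanesulfonate | COc1cccc2ccc(Br)c(O[Si](OS(=O)(=O)C(F)(F)F)(C(C)(C)C)C(C)(C)C)c12 | intermediate
10 | {4-[4-(benzyloxy)-5-methoxynaphthalen-1-yl]-8-methoxynaphthalen-1-yl}oxy[(2-bromo-8-methoxynaphthalen-1-yl)oxy]di-tert-butylsilane | COc1cccc2ccc(Br)c(O[Si](C(C)(C)C)(C(C)(C)C)Oc3ccc(-c4ccc(OCc5ccccc5)c5c(OC)cccc45)c4cccc(OC)c34)c12 | intermediate
11 | di-tert-butylsilylene derivative (1,3,2-dioxasilepine) of 4-[4-(benzyloxy)-5-methoxynaphthalen-1-yl]-8,8'-dimethoxy-[2,2'-binaphthalene]-1,1'-diol | COc1cccc2ccc3c(O[Si](C(C)(C)C)(C(C)(C)C)Oc4c-3cc(-c5ccc(OCc6ccccc6)c6c(OC)cccc56)c5cccc(OC)c45)c12 | intermediate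
12 | 4-[4-(benzyloxy)-5-methoxynaphthalen-1-yl]-8,8'-dimethoxy-[2,2'-binaphthalene]-1,1'-diol | COc1cccc2ccc(-c3cc(-c4ccc(OCc5ccccc5)c5c(OC)cccc45)c4cccc(OC)c4c3O)c(O)c12 | intermediate
13 | 4-(4-hydroxy-5-methoxynaphthalen-1-yl)-8,8'-dimethoxy-[2,2'-binaphthalene]-1,1'-diol | COc1cccc2ccc(-c3cc(-c4ccc(O)c5c(OC)cccc45)c4cccc(OC)c4c3O)c(O)c12 | target

**Step count and risks**

Total steps: 7. Longest linear sequence: 6 (steps 1, 2, 4, 5, 6, 7); step 3 is a one-step branch that joins at step 4.

Step 5 (most likely to fail). Oxidative addition into the electron-rich, doubly flanked aryl bromide may be slow, so that hydrodebromination, C–H activation of a tert-butyl group or cleavage of an Si–O bond by pivalate at 140 °C overtakes the ring closure. The fallback forms the same A C2–B C2 bond by an intermolecular Suzuki–Miyaura coupling and sets out from 5 and 7. Amine-catalysed NBS bromination of 5, whose para position is blocked by ring C, would give 4'-(benzyloxy)-3-bromo-5,5'-dimethoxy-[1,1'-binaphthalen]-4-ol F1. In parallel, 7 would be benzylated (BnBr, K2CO3, DMF) to 1-(benzyloxy)-2-bromo-8-methoxynaphthalene F2, and Miyaura borylation (B2pin2, Pd(dppf)Cl2, KOAc, dioxane, 90 °C) would give 2-[1-(benzyloxy)-8-methoxynaphthalen-2-yl]-4,4,5,5-tetramethyl-1,3,2-dioxaborolane F3. Coupling of F1 with F3 (Pd(OAc)2, SPhos, K3PO4, toluene/H2O, 80 °C) would give 1'-(benzyloxy)-4-[4-(benzyloxy)-5-methoxynaphthalen-1-yl]-8,8'-dimethoxy-[2,2'-binaphthalen]-1-ol F4. Hydrogenolysis of both benzyl ethers (H2, Pd/C) would then come back to the route at 13.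

Step 1. The radical coupling may not stay at the para carbons (ortho–para and ortho–ortho unions, further oligomerisation), and naphthol may add to the quinone in conjugate fashion. The fallback builds the B C4–C C4 bond by cross-coupling and sets out from 1. NBS in MeCN at −20 °C without amine (para-bromination) would give 4-bromo-8-methoxynaphthalen-1-ol F5. Benzylation (BnBr, K2CO3, DMF) would give 1-(benzyloxy)-4-bromo-8-methoxynaphthalene F6, and Miyaura borylation (B2pin2, Pd(dppf)Cl2, KOAc, dioxane, 90 °C) would give 2-[4-(benzyloxy)-5-methoxynaphthalen-1-yl]-4,4,5,5-tetramethyl-1,3,2-dioxaborolane F7. Suzuki–Miyaura coupling of F7 with unprotected F5 (Pd(OAc)2, SPhos, K3PO4, toluene/H2O, 80 °C) would come back to the route at 5, which also replaces the statistical monobenzylation of step 2.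

Step 3. With the hydroxyl hydrogen-bonded to the peri methoxy group, ortho delivery of bromine may fail, so that bromination runs para to the hydroxyl (C4) or para to the methoxy group (C5), or goes on to double bromination. The fallback fixes the position by directed ortho-metalation and sets out from 1. MOMCl and iPr2NEt in CH2Cl2 would give 1-methoxy-8-(methoxymethoxy)naphthalene F8. Lithiation with n-BuLi/TMEDA in THF (−78 to 0 °C) should occur at C2, since the methoxymethoxy group is the stronger director and the peri position is blocked. Quenching with BrCl2C–CCl2Br would give 2-bromo-8-methoxy-1-(methoxymethoxy)naphthalene F9, and HCl in MeOH would come back to the route at 7.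

**Further compounds**

F1 | step 5 | 4'-(benzyloxy)-3-bromo-5,5'-dimethoxy-[1,1'-binaphthalen]-4-ol | COc1cccc2c(-c3ccc(OCc4ccccc4)c4c(OC)cccc34)cc(Br)c(O)c12
F2 | step 5 | 1-(benzyloxy)-2-bromo-8-methoxynaphthalene | COc1cccc2ccc(Br)c(OCc3ccccc3)c12
F3 | step 5 | 2-[1-(benzyloxy)-8-methoxynaphthalen-2-yl]-4,4,5,5-tetramethyl-1,3,2-dioxaborolane | COc1cccc2ccc(B3OC(C)(C)C(C)(C)O3)c(OCc3ccccc3)c12
F4 | step 5 | 1'-(benzyloxy)-4-[4-(benzyloxy)-5-methoxynaphthalen-1-yl]-8,8'-dimethoxy-[2,2'-binaphthalen]-1-ol | COc1cccc2ccc(-c3cc(-c4ccc(OCc5ccccc5)c5c(OC)cccc45)c4cccc(OC)c4c3O)c(OCc3ccccc3)c12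
F5 | step 1 | 4-bromo-8-methoxynaphthalen-1-ol | COc1cccc2c(Br)ccc(O)c12
F6 | step 1 | 1-(benzyloxy)-4-bromo-8-methoxynaphthalene | COc1cccc2c(Br)ccc(OCc3ccccc3)c12
F7 | step 1 | 2-[4-(benzyloxy)-5-methoxynaphthalen-1-yl]-4,4,5,5-tetramethyl-1,3,2-dioxaborolane | COc1cccc2c(B3OC(C)(C)C(C)(C)O3)ccc(OCc3ccccc3)c12
F8 | step 3 | 1-methoxy-8-(methoxymethoxy)naphthalene | COCOc1cccc2cccc(OC)c12
F9 | step 3 | 2-bromo-8-methoxy-1-(methoxymethoxy)naphthalene | COCOc1c(Br)ccc2cccc(OC)c12
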